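**Retrosynthetic overview**
- Amaurone B ⇒ cyclohexane E-enal diacetate + 2-(but-2-en-2-yl)-6-methoxy-3,5-dimethyl-γ-pyranone; a vinylogous aldol condensation makes the central CH=CH, and the enal comes from the cyclohexanecarbaldehyde by Wittig reaction.
- Cyclohexane ⇒ acyclic keto-aldehyde: the C3–C4 bond and the C3/C4 cis-diol come from a light-driven, samarium-catalysed pinacol cyclisation directed by the free C5 hydroxyl.
- Keto-aldehyde ⇒ diene (double ozonolysis) ⇒ chelation-controlled MeMgBr addition (C5) ⇒ dianionic Ireland–Claisen rearrangement of a tiglyl L-malate (C1, C2) ⇒ L-malic acid (C6, the only purchased stereocentre).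
- Ring order: the pyranone is built separately (steps 13–14); the carbocycle is the only ring closed on the main line (step 9); the two are joined last (step 15).

Assumption: ring atoms are numbered C1 (side chain), C2 (Me), C3 (Me, OH), C4 (OAc), C5 (Me, OH), C6 (OAc). The given SMILES is 1R,2S,3R,4R,5S,6S, with all four oxygens on one face and the C1 chain and the three methyls on the other.

**Step 1**
Reactants: 1 L-malic acid; 2 2,2-dimethoxypropane
Product: 3 2-[(4S)-2,2-dimethyl-5-oxo-1,3-dioxolan-4-yl]acetic acid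
Conditions: 2,2-dimethoxypropane, p-TsOH (cat.), rt
Reagents that add atoms: 2,2-dimethoxypropane (2), COC(C)(C)OC
Why: Acid-catalysed trans-acetalisation ties the α-hydroxy acid as a dioxolanone and leaves the β-carboxyl free; the malic acid stereocentre (future C6, S) is untouched.

**Step 2**
Reactants: 3 2-[(4S)-2,2-dimethyl-5-oxo-1,3-dioxolan-4-yl]acetic acid; 4 (2E)-2-methylbut-2-en-1-ol (tiglyl alcohol)
Product: 5 (2E)-2-methylbut-2-en-1-yl [(4S)-2,2-dimethyl-5-oxo-1,3-dioxolan-4-yl]acetate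
Conditions: DCC, DMAP (5 mol%), CH2Cl2, 0 °C to rt
Reagents that add atoms: (2E)-2-methylbut-2-en-1-ol (4), C/C=C(\C)CO
Why: Steglich esterification of the only free carboxyl installs the allyl partner for the later [3,3] shift without touching the stereocentre.

**Step 3**
Reactants: 5 (2E)-2-methylbut-2-en-1-yl [(4S)-2,2-dimethyl-5-oxo-1,3-dioxolan-4-yl]acetate; 6 morpholine
Product: 7 (2E)-2-methylbut-2-en-1-yl (3S)-3-hydroxy-4-(morpholin-4-yl)-4-oxobutanoate
Conditions: morpholine (1.5 equiv), THF, rt to 40 °C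
Reagents that add atoms: morpholine (6), C1COCCN1
Why: Aminolysis of the activated dioxolanone (an acyl acetal) is far faster than attack on the allyl ester and unmasks the β-hydroxyl while giving a morpholine amide as ketone precursor.

**Step 4**
Reactants: 7 (2E)-2-methylbut-2-en-1-yl (3S)-3-hydroxy-4-(morpholin-4-yl)-4-oxobutanoate
Product: 9 (2R,3S)-2-[(1S)-1-hydroxy-2-(morpholin-4-yl)-2-oxoethyl]-3,4-dimethylpent-4-enoic acid, via dilithium alkoxide enolate 8 (not isolated)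
Conditions: LDA (2.3 equiv), THF, −78 °C then 55 °C; 1 M HCl
Reagents that add atoms: none
Why: Dianionic Ireland–Claisen rearrangement: the lithium-chelated alkoxide/(Z)-enolate (the Fráter–Seebach dianion) reacts through a chair on the face anti to the amide-bearing substituent, setting C1 (R) anti to the C6 hydroxyl, and the E-alkene of the tiglyl unit sets C2 (S) cis to the future side chain.

**Step 5**
Reactants: 9 (2R,3S)-2-[(1S)-1-hydroxy-2-(morpholin-4-yl)-2-oxoethyl]-3,4-dimethylpent-4-enoic acid; 10 (2-methylprop-1-en-1-yl)magnesium bromide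
Product: 11 (2R,3S)-2-[(1S)-1-hydroxy-4-methyl-2-oxopent-3-en-1-yl]-3,4-dimethylpent-4-enoic acid
Conditions: Grignard 10 (4 equiv), THF, 0 °C to rt; inverse quench into cold 1 M HCl
Reagents that add atoms: (2-methylprop-1-en-1-yl)magnesium bromide (10), CC(C)=C[Mg]Br
Why: Grignard acylation of a morpholine amide stops at the ketone (chelated tetrahedral intermediate), the carboxylate and alkoxide are inert, and the β,β-disubstituted enone resists conjugate addition of the liberated amine.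

**Step 6**
Reactants: 11 (2R,3S)-2-[(1S)-1-hydroxy-4-methyl-2-oxopent-3-en-1-yl]-3,4-dimethylpent-4-enoic acid; 12 methylmagnesium bromide
Product: 14 (2S,3S,4R)-4,6-dimethyl-2-[(2S)-3-methylbut-3-en-2-yl]hept-5-ene-1,3,4-triol, via bromomagnesium hydroxy carboxylate 13 (not isolated)
Conditions: MeMgBr (4 equiv), THF, −78 to −20 °C; then LiAlH4 (4 equiv), reflux; Fieser work-up
Reagents that add atoms: methylmagnesium bromide (12), C[Mg]Br
Why: Cram-chelate-controlled 1,2-addition to the magnesium α-alkoxy ketone from the face opposite the C1 branch sets the C5 carbinol with its oxygen cis to O6 in the future ring, and in-pot LiAlH4 reduction of the carboxylate avoids acid contact of the tertiary allylic alcohol and γ-lactonisation.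

**Step 7**
Reactants: 14 (2S,3S,4R)-4,6-dimethyl-2-[(2S)-3-methylbut-3-en-2-yl]hept-5-ene-1,3,4-triol; 15 chlorotriethylsilane
Product: 16 (2S,3S,4R)-4,6-dimethyl-2-[(2S)-3-methylbut-3-en-2-yl]-1-[(triethylsilyl)oxy]hept-5-ene-3,4-diol
Conditions: TESCl (1.05 equiv), imidazole, CH2Cl2, −40 to −20 °C
Reagents that add atoms: chlorotriethylsilane (15), CC[Si](Cl)(CC)CC
Why: Low-temperature silylation is selective for the primary hydroxyl and prevents lactol formation with the aldehyde made in the next step.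

**Step 8**
Reactants: 16 (2S,3S,4R)-4,6-dimethyl-2-[(2S)-3-methylbut-3-en-2-yl]-1-[(triethylsilyl)oxy]hept-5-ene-3,4-diol; 17 ozone
Product: 19 (2S,3S,4S)-2,3-dihydroxy-2-methyl-4-[(2S)-3-oxobutan-2-yl]-5-[(triethylsilyl)oxy]pentanal, via bis-ozonide 18 (not isolated)
Conditions: O3, CH2Cl2, −78 °C; PPh3 (2.2 equiv), −78 °C to rt; used crude
Reagents that add atoms: ozone (17), [O-][O+]=O
Why: Ozonolysis (Criegee mechanism) with neutral reductive work-up cleaves both electron-rich alkenes to the C4 aldehyde and the C3 methyl ketone without epimerising C2 next to the new ketone.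

**Step 9**
Reactants: 19 (2S,3S,4S)-2,3-dihydroxy-2-methyl-4-[(2S)-3-oxobutan-2-yl]-5-[(triethylsilyl)oxy]pentanal
Product: 20 (1R,2R,3S,4S,5S,6S)-1,3,6-trimethyl-5-{[(triethylsilyl)oxy]methyl}cyclohexane-1,2,3,4-tetrol
Conditions: SmI2 (15 mol%), 3DPAFIPN (2 mol%), Hantzsch ester (1.5 equiv), 2,6-lutidinium triflate (20 mol%), degassed THF, 456 nm LEDs, 25 °C
Reagents that add atoms: none
Why: Proposed new method: a visible-light-driven, samarium-catalysed intramolecular ketone–aldehyde pinacol coupling in which the reduced cyanoarene photocatalyst (about −1.6 V) regenerates Sm(II) from Sm(III) with Hantzsch ester as terminal 2 e−/2 H+ donor; Sm(II) reduces the chelated α-hydroxy aldehyde to a ketyl that adds in a chair to the Sm-bound C3 ketone (a second Sm(II) reduces the alkoxy radical), the metal bridging O3, O4 and the C5 alkoxide so that the cis-diol forms on the face of the C5 hydroxyl (C3 R, C4 R; axial–equatorial–axial triol with C3-Me equatorial), and lutidinium protonolysis turns the catalyst over; the closest known reaction type is the stoichiometric SmI2 pinacol cyclisation of keto-aldehydes, together with photoredox pinacol couplings of aryl carbonyls.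

**Step 10**
Reactants: 20 (1R,2R,3S,4S,5S,6S)-1,3,6-trimethyl-5-{[(triethylsilyl)oxy]methyl}cyclohexane-1,2,3,4-tetrol; 21 acetic anhydride
Product: 22 (1R,2R,3S,4S,5S,6S)-1,3-dihydroxy-1,3,6-trimethyl-5-{[(triethylsilyl)oxy]methyl}cyclohexane-2,4-diyl diacetate
Conditions: Ac2O (2.6 equiv), pyridine, DMAP (5 mol%), CH2Cl2, 0 °C to rt
Reagents that add atoms: acetic anhydride (21), CC(=O)OC(C)=O
Why: DMAP-catalysed acetylation takes the two equatorial secondary hydroxyls (C4, C6), while the axial tertiary hydroxyls do not react under these conditions.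

**Step 11**
Reactants: 22 (1R,2R,3S,4S,5S,6S)-1,3-dihydroxy-1,3,6-trimethyl-5-{[(triethylsilyl)oxy]methyl}cyclohexane-2,4-diyl diacetate
Product: 23 (1R,2R,3S,4S,5R,6S)-5-formyl-1,3-dihydroxy-1,3,6-trimethylcyclohexane-2,4-diyl diacetate
Conditions: (COCl)2 (2.5 equiv), DMSO (5 equiv), CH2Cl2, −78 to −40 °C; Et3N, −78 to −20 °C; pH 7 buffer
Reagents that add atoms: none
Why: Swern oxidation cleaves and oxidises a primary triethylsilyl ether directly (chlorosulfonium desilylation, then alkoxysulfonium ylide collapse), leaving tertiary alcohols and acetates alone; the equatorial C6 acetate is poorly aligned for E1cB loss and C1 stays equatorial.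

**Step 12**
Reactants: 23 (1R,2R,3S,4S,5R,6S)-5-formyl-1,3-dihydroxy-1,3,6-trimethylcyclohexane-2,4-diyl diacetate; 24 2-(triphenyl-λ5-phosphanylidene)propanal
Product: 25 (1R,2R,3S,4S,5R,6S)-1,3-dihydroxy-1,3,6-trimethyl-5-[(1E)-2-methyl-3-oxoprop-1-en-1-yl]cyclohexane-2,4-diyl diacetate
Conditions: ylide 24 (2 equiv), toluene, 80 °C
Reagents that add atoms: 2-(triphenyl-λ5-phosphanylidene)propanal (24), CC(C=O)=P(c1ccccc1)(c1ccccc1)c1ccccc1
Why: Wittig reaction with the stabilised α-methyl formyl ylide gives the E-trisubstituted enal under neutral conditions, so the β-acetate and the C1 configuration survive.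

**Step 13**
Reactants: 26 methyl 2-methyl-3-oxopentanoate; 27 methyl (2E)-2-methylbut-2-enoate (methyl tiglate)
Product: 29 6-[(2E)-but-2-en-2-yl]-4-hydroxy-3,5-dimethyl-2H-pyran-2-one, via diketo ester 28 (not isolated)
Conditions: 26 (2 equiv), LDA (4.1 equiv), THF, −78 to 0 °C; 27; AcOH; then DBU, toluene, 80 °C
Reagents that add atoms: methyl (2E)-2-methylbut-2-enoate (27), COC(=O)/C(C)=C/C
Why: Claisen-type acylation of the β-keto ester dianion at its γ-carbon, then base-mediated enol lactonisation, builds the 4-hydroxy-2-pyranone ring; no stereocentre is involved.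

**Step 14**
Reactants: 29 6-[(2E)-but-2-en-2-yl]-4-hydroxy-3,5-dimethyl-2H-pyran-2-one; 30 methyl trifluoromethanesulfonate
Product: 31 2-[(2E)-but-2-en-2-yl]-6-methoxy-3,5-dimethyl-4H-pyran-4-one
Conditions: MeOTf (1.2 equiv), CH2Cl2, rt; sat. NaHCO3
Reagents that add atoms: methyl trifluoromethanesulfonate (30), COS(=O)(=O)C(F)(F)F
Why: Hard O-methylation at the lactone carbonyl oxygen gives the 2-methoxy-4-pyranone regioselectively after loss of a proton.

**Step 15**
Reactants: 25 (1R,2R,3S,4S,5R,6S)-1,3-dihydroxy-1,3,6-trimethyl-5-[(1E)-2-methyl-3-oxoprop-1-en-1-yl]cyclohexane-2,4-diyl diacetate; 31 2-[(2E)-but-2-en-2-yl]-6-methoxy-3,5-dimethyl-4H-pyran-4-one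
Product: 34 amaurone B, via lithium aldolate 32 (not isolated), via allylic mesylate 33 (not isolated)
Conditions: 31 (1.5 equiv), LiHMDS (1.5 equiv), THF, −78 °C; 25, −78 °C; MsCl (1.3 equiv), −78 to −20 °C; DBU, rt
Reagents that add atoms: 2-[(2E)-but-2-en-2-yl]-6-methoxy-3,5-dimethyl-4H-pyran-4-one (31), COc1oc(/C(C)=C/C)c(C)c(=O)c1C
Why: Vinylogous aldol condensation: deprotonation of the ε-methyl gives a trienolate whose only unhindered terminus adds to the enal, and mesylation with E1cB elimination gives the fully conjugated all-E triene without touching the ring stereocentres.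

**Compound list**
1 | L-malic acid, (2S)-2-hydroxybutanedioic acid | OC(=O)C[C@H](O)C(=O)O | starting material
2 | 2,2-dimethoxypropane | COC(C)(C)OC | starting material
3 | 2-[(4S)-2,2-dimethyl-5-oxo-1,3-dioxolan-4-yl]acetic acid | CC1(C)OC(=O)[C@H](CC(=O)O)O1 | intermediate
4 | (2E)-2-methylbut-2-en-1-ol (tiglyl alcohol) | C/C=C(\C)CO | starting material
5 | (2E)-2-methylbut-2-en-1-yl [(4S)-2,2-dimethyl-5-oxo-1,3-dioxolan-4-yl]acetate | C/C=C(\C)COC(=O)C[C@@H]1OC(C)(C)OC1=O | intermediate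
6 | morpholine | C1COCCN1 | starting material
7 | (2E)-2-methylbut-2-en-1-yl (3S)-3-hydroxy-4-(morpholin-4-yl)-4-oxobutanoate | C/C=C(\C)COC(=O)C[C@H](O)C(=O)N1CCOCC1 | intermediate
8 | dilithium alkoxide/(Z)-ester enolate of 7 (chelated dianion, not isolated) | C/C=C(\C)CO/C([O-])=C/[C@H]([O-])C(=O)N1CCOCC1.[Li+].[Li+] | intermediate
9 | (2R,3S)-2-[(1S)-1-hydroxy-2-(morpholin-4-yl)-2-oxoethyl]-3,4-dimethylpent-4-enoic acid | OC(=O)[C@H]([C@H](C)C(C)=C)[C@H](O)C(=O)N1CCOCC1 | intermediate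
10 | (2-methylprop-1-en-1-yl)magnesium bromide | CC(C)=C[Mg]Br | starting material
11 | (2R,3S)-2-[(1S)-1-hydroxy-4-methyl-2-oxopent-3-en-1-yl]-3,4-dimethylpent-4-enoic acid | OC(=O)[C@H]([C@H](C)C(C)=C)[C@H](O)C(=O)C=C(C)C | intermediate
12 | methylmagnesium bromide | C[Mg]Br | starting material
13 | (2R,3S)-2-[(1S,2R)-1,2-dihydroxy-2,4-dimethylpent-3-en-1-yl]-3,4-dimethylpent-4-enoic acid, present as its bromomagnesium carboxylate/alkoxide (drawn as free acid, not isolated) | OC(=O)[C@H]([C@H](C)C(C)=C)[C@H](O)[C@](C)(O)C=C(C)C | intermediate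
14 | (2S,3S,4R)-4,6-dimethyl-2-[(2S)-3-methylbut-3-en-2-yl]hept-5-ene-1,3,4-triol | OC[C@H]([C@H](C)C(C)=C)[C@H](O)[C@](C)(O)C=C(C)C | intermediate
15 | chlorotriethylsilane | CC[Si](Cl)(CC)CC | starting material
16 | (2S,3S,4R)-4,6-dimethyl-2-[(2S)-3-methylbut-3-en-2-yl]-1-[(triethylsilyl)oxy]hept-5-ene-3,4-diol | CC[Si](CC)(CC)OC[C@H]([C@H](C)C(C)=C)[C@H](O)[C@](C)(O)C=C(C)C | intermediate
17 | ozone | [O-][O+]=O | starting material
18 | bis(1,2,4-trioxolane) of 16 (both alkenes as secondary ozonides, ozonide carbons as mixtures, not isolated) | CC[Si](CC)(CC)OC[C@H]([C@H](C)C1(C)OCOO1)[C@H](O)[C@](C)(O)C1OC(C)(C)OO1 | intermediate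
19 | (2S,3S,4S)-2,3-dihydroxy-2-methyl-4-[(2S)-3-oxobutan-2-yl]-5-[(triethylsilyl)oxy]pentanal | CC[Si](CC)(CC)OC[C@H]([C@H](C)C(C)=O)[C@H](O)[C@](C)(O)C=O | intermediate
20 | (1R,2R,3S,4S,5S,6S)-1,3,6-trimethyl-5-{[(triethylsilyl)oxy]methyl}cyclohexane-1,2,3,4-tetrol | CC[Si](CC)(CC)OC[C@@H]1[C@H](C)[C@@](C)(O)[C@@H](O)[C@@](C)(O)[C@H]1O | intermediate
21 | acetic anhydride | CC(=O)OC(C)=O | starting material
22 | (1R,2R,3S,4S,5S,6S)-1,3-dihydroxy-1,3,6-trimethyl-5-{[(triethylsilyl)oxy]methyl}cyclohexane-2,4-diyl diacetate | CC[Si](CC)(CC)OC[C@@H]1[C@H](C)[C@@](C)(O)[C@@H](OC(C)=O)[C@@](C)(O)[C@H]1OC(C)=O | intermediate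
23 | (1R,2R,3S,4S,5R,6S)-5-formyl-1,3-dihydroxy-1,3,6-trimethylcyclohexane-2,4-diyl diacetate | O=C[C@@H]1[C@H](C)[C@@](C)(O)[C@@H](OC(C)=O)[C@@](C)(O)[C@H]1OC(C)=O | intermediate
24 | 2-(triphenyl-λ5-phosphanylidene)propanal | CC(C=O)=P(c1ccccc1)(c1ccccc1)c1ccccc1 | starting material
25 | (1R,2R,3S,4S,5R,6S)-1,3-dihydroxy-1,3,6-trimethyl-5-[(1E)-2-methyl-3-oxoprop-1-en-1-yl]cyclohexane-2,4-diyl diacetate | O=C/C(C)=C/[C@@H]1[C@H](C)[C@@](C)(O)[C@@H](OC(C)=O)[C@@](C)(O)[C@H]1OC(C)=O | intermediate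
26 | methyl 2-methyl-3-oxopentanoate (racemic) | CCC(=O)C(C)C(=O)OC | starting material
27 | methyl (2E)-2-methylbut-2-enoate (methyl tiglate) | COC(=O)/C(C)=C/C | starting material
28 | methyl (6E)-2,4,6-trimethyl-3,5-dioxooct-6-enoate (not isolated) | COC(=O)C(C)C(=O)C(C)C(=O)/C(C)=C/C | intermediate
29 | 6-[(2E)-but-2-en-2-yl]-4-hydroxy-3,5-dimethyl-2H-pyran-2-one | Cc1c(O)c(C)c(/C(C)=C/C)oc1=O | intermediate
30 | methyl trifluoromethanesulfonate | COS(=O)(=O)C(F)(F)F | starting material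
31 | 2-[(2E)-but-2-en-2-yl]-6-methoxy-3,5-dimethyl-4H-pyran-4-one | COc1oc(/C(C)=C/C)c(C)c(=O)c1C | intermediate
32 | lithium alkoxide of (1R,2R,3S,4S,5R,6S)-1,3-dihydroxy-5-[(1E,5E)-3-hydroxy-6-(6-methoxy-3,5-dimethyl-4-oxo-4H-pyran-2-yl)-2-methylhepta-1,5-dien-1-yl]-1,3,6-trimethylcyclohexane-2,4-diyl diacetate (both carbinol epimers, not isolated) | COc1oc(/C(C)=C/CC([O-])/C(C)=C/[C@@H]2[C@H](C)[C@@](C)(O)[C@@H](OC(C)=O)[C@@](C)(O)[C@H]2OC(C)=O)c(C)c(=O)c1C.[Li+] | intermediate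
33 | 3′-O-methanesulfonate of the aldol adduct in 32 (not isolated) | COc1oc(/C(C)=C/CC(OS(C)(=O)=O)/C(C)=C/[C@@H]2[C@H](C)[C@@](C)(O)[C@@H](OC(C)=O)[C@@](C)(O)[C@H]2OC(C)=O)c(C)c(=O)c1C | intermediate
34 | amaurone B, (1R,2R,3S,4S,5R,6S)-1,3-dihydroxy-5-[(1E,3E,5E)-6-(6-methoxy-3,5-dimethyl-4-oxo-4H-pyran-2-yl)-2-methylhepta-1,3,5-trien-1-yl]-1,3,6-trimethylcyclohexane-2,4-diyl diacetate | COc1oc(/C(C)=C/C=C/C(C)=C/[C@@H]2[C@H](C)[C@@](C)(O)[C@@H](OC(C)=O)[C@@](C)(O)[C@H]2OC(C)=O)c(C)c(=O)c1C | target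

**Step count**
Total: 15 steps. Longest linear sequence: 13 steps (steps 1–12 and 15, from L-malic acid); the pyranone branch is steps 13–14.

**Three steps most likely to fail**

Step 9 (proposed photochemical pinacol). Risks are slow samarium turnover, retro-aldol or α-ketol rearrangement of 19 at the Lewis-acidic metal, and a trans-diol. The fallback uses known chemistry and a different ring-closing logic; it sets out from diene 16 and comes back at tetrol 20. Ring-closing metathesis of 16 (Hoveyda–Grubbs II, toluene, 80 °C) gives (1S,2R,5S,6S)-2,4,5-trimethyl-6-{[(triethylsilyl)oxy]methyl}cyclohex-3-ene-1,2-diol F5. Hydroxyl-directed dihydroxylation of the ring alkene with stoichiometric OsO4·TMEDA (CH2Cl2, −78 °C, then aqueous Na2SO3) adds both oxygens syn to the C5 hydroxyl and anti to the C2 methyl, which is the all-cis tetrol 20.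

Step 15 (vinylogous aldol condensation). Risks are γ- instead of ε-attack of the trienolate, 1,4-addition, and E/Z mixtures. The fallback sets out from enal 25 and comes back at 34, moving the nucleophilic site to the well-precedented γ-position of a 6-ethyl pyranone.
- Wittig homologation of 25 with (triphenylphosphoranylidene)acetaldehyde gives (1R,2R,3S,4S,5R,6S)-1,3-dihydroxy-1,3,6-trimethyl-5-[(1E,3E)-2-methyl-5-oxopenta-1,3-dien-1-yl]cyclohexane-2,4-diyl diacetate F6.
- In parallel, the dianion of 26 is acylated with methyl propanoate to methyl 2,4-dimethyl-3,5-dioxoheptanoate F7, cyclised with DBU to 6-ethyl-4-hydroxy-3,5-dimethyl-2H-pyran-2-one F8, and O-methylated with MeOTf to 2-ethyl-6-methoxy-3,5-dimethyl-4H-pyran-4-one F9.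
- Lithiation of F9 (LiHMDS, −78 °C) and addition to F6 gives the aldol (1R,2R,3S,4S,5R,6S)-1,3-dihydroxy-5-[(1E,3E)-5-hydroxy-6-(6-methoxy-3,5-dimethyl-4-oxo-4H-pyran-2-yl)-2-methylhepta-1,3-dien-1-yl]-1,3,6-trimethylcyclohexane-2,4-diyl diacetate F10.
- Mesylation gives the 5′-methanesulfonate of that aldol F11, and DBU elimination returns to 34.

Step 4 (dianionic Ireland–Claisen). Risks are retro-aldol of the β-alkoxide before enolisation and modest diastereoselectivity or yield on this multifunctional dianion. The fallback sets out from 7 and comes back at 9, replacing chelate control by a non-chelated silyl ketene acetal; its facial selectivity is less certain and may be lower.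
- TBSCl/imidazole gives (2E)-2-methylbut-2-en-1-yl (3S)-3-[(tert-butyldimethylsilyl)oxy]-4-(morpholin-4-yl)-4-oxobutanoate F1.
- LDA in THF/DMPU with TMSCl gives the (Z)-O-trimethylsilyl ketene acetal of that ester F2.
- Warming effects the [3,3] shift to trimethylsilyl (2R,3S)-2-[(1S)-1-[(tert-butyldimethylsilyl)oxy]-2-(morpholin-4-yl)-2-oxoethyl]-3,4-dimethylpent-4-enoate F3.
- Aqueous work-up gives (2R,3S)-2-[(1S)-1-[(tert-butyldimethylsilyl)oxy]-2-(morpholin-4-yl)-2-oxoethyl]-3,4-dimethylpent-4-enoic acid F4, and HF·pyridine returns to 9.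

**Further compounds**
F1 | step 4 | (2E)-2-methylbut-2-en-1-yl (3S)-3-[(tert-butyldimethylsilyl)oxy]-4-(morpholin-4-yl)-4-oxobutanoate | C/C=C(\C)COC(=O)C[C@H](O[Si](C)(C)C(C)(C)C)C(=O)N1CCOCC1
F2 | step 4 | (Z)-O-trimethylsilyl ketene acetal of F1 | C/C=C(\C)CO/C(O[Si](C)(C)C)=C/[C@H](O[Si](C)(C)C(C)(C)C)C(=O)N1CCOCC1
F3 | step 4 | trimethylsilyl (2R,3S)-2-[(1S)-1-[(tert-butyldimethylsilyl)oxy]-2-(morpholin-4-yl)-2-oxoethyl]-3,4-dimethylpent-4-enoate | C[Si](C)(C)OC(=O)[C@H]([C@H](C)C(C)=C)[C@H](O[Si](C)(C)C(C)(C)C)C(=O)N1CCOCC1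
F4 | step 4 | (2R,3S)-2-[(1S)-1-[(tert-butyldimethylsilyl)oxy]-2-(morpholin-4-yl)-2-oxoethyl]-3,4-dimethylpent-4-enoic acid | OC(=O)[C@H]([C@H](C)C(C)=C)[C@H](O[Si](C)(C)C(C)(C)C)C(=O)N1CCOCC1
F5 | step 9 | (1S,2R,5S,6S)-2,4,5-trimethyl-6-{[(triethylsilyl)oxy]methyl}cyclohex-3-ene-1,2-diol | CC[Si](CC)(CC)OC[C@@H]1[C@H](C)C(C)=C[C@@](C)(O)[C@H]1O
F6 | step 15 | (1R,2R,3S,4S,5R,6S)-1,3-dihydroxy-1,3,6-trimethyl-5-[(1E,3E)-2-methyl-5-oxopenta-1,3-dien-1-yl]cyclohexane-2,4-diyl diacetate | O=C/C=C/C(C)=C/[C@@H]1[C@H](C)[C@@](C)(O)[C@@H](OC(C)=O)[C@@](C)(O)[C@H]1OC(C)=O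
F7 | step 15 | methyl 2,4-dimethyl-3,5-dioxoheptanoate | CCC(=O)C(C)C(=O)C(C)C(=O)OC
F8 | step 15 | 6-ethyl-4-hydroxy-3,5-dimethyl-2H-pyran-2-one | CCc1oc(=O)c(C)c(O)c1C
F9 | step 15 | 2-ethyl-6-methoxy-3,5-dimethyl-4H-pyran-4-one | CCc1oc(OC)c(C)c(=O)c1C
F10 | step 15 | (1R,2R,3S,4S,5R,6S)-1,3-dihydroxy-5-[(1E,3E)-5-hydroxy-6-(6-methoxy-3,5-dimethyl-4-oxo-4H-pyran-2-yl)-2-methylhepta-1,3-dien-1-yl]-1,3,6-trimethylcyclohexane-2,4-diyl diacetate (side-chain epimers) | COc1oc(C(C)C(O)/C=C/C(C)=C/[C@@H]2[C@H](C)[C@@](C)(O)[C@@H](OC(C)=O)[C@@](C)(O)[C@H]2OC(C)=O)c(C)c(=O)c1C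
F11 | step 15 | 5′-methanesulfonate of F10 | COc1oc(C(C)C(OS(C)(=O)=O)/C=C/C(C)=C/[C@@H]2[C@H](C)[C@@](C)(O)[C@@H](OC(C)=O)[C@@](C)(O)[C@H]2OC(C)=O)c(C)c(=O)c1C
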